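**Retrosynthetic overview**
1. The C6–C1′ bond is made last. A C6-zincated α-methoxy-γ-pyrone (an α-alkoxyvinyl metal, so a masked acyl anion and also a β-acylvinyl anion) is joined to the CH2Br carbon of 11-bromoundecyl acetate. Both carbons are innately electrophilic.
2. The zinc reagent comes from direct C–H zincation of the 6-unsubstituted 2-methoxy-3,5-dimethyl-4-pyrone. The pyrone is its own mask, so no unmasking step follows.
3. That pyrone comes from 4-hydroxy-3,5-dimethyl-2-pyrone by methylation at the lactone carbonyl oxygen.
4. The only ring is formed first, by γ-formylation of the dianion of methyl 2-methyl-3-oxopentanoate followed by lactonisation.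
5. The side chain comes from acetylation of 11-bromoundecan-1-ol.

Assumption: the target has no stereocentre and no stereogenic double bond, so it is achiral and needs no enantiocontrol. Compound 1 is used as the racemate, and its labile stereocentre disappears in step 1.

Abbreviations: TMP = 2,2,6,6-tetramethylpiperidide; IPr = 1,3-bis(2,6-diisopropylphenyl)imidazol-2-ylidene.

**Step 1**
Reactants: 1 methyl 2-methyl-3-oxopentanoate; 2 methyl formate
Product: 5 4-hydroxy-3,5-dimethyl-2H-pyran-2-one, via ketoester dianion 3 (not isolated), via formyl ketoester 4 (not isolated)
Conditions: 1 (2.0 equiv), NaH then n-BuLi, THF, 0 °C; 2 (1.0 equiv), −78 → 0 °C; aq HCl; crude, DBU, PhMe, 60 °C; aq HCl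
Reagents that add atoms: none
Why: This is a Claisen-type formylation of a β-ketoester dianion, which reacts only at its more basic γ-carbon while the second equivalent of dianion takes up the acidic proton of the product, and DBU then lactonises the hydroxymethylene enol onto the methyl ester to give the stable 4-hydroxy-2-pyrone, erasing the labile stereocentres and setting none.

**Step 2**
Reactants: 5 4-hydroxy-3,5-dimethyl-2H-pyran-2-one
Product: 7 2-methoxy-3,5-dimethyl-4H-pyran-4-one, via hydroxypyrylium triflate 6 (not isolated)
Conditions: MeOTf (1.2 equiv), CH2Cl2, 0 °C → rt, 16 h; aqueous wash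
Reagents that add atoms: methyl trifluoromethanesulfonate, COS(=O)(=O)C(F)(F)F
Why: This is O-methylation through a pyrylium salt, in which the hard electrophile under base-free conditions attacks the most basic lone pair (the lactone carbonyl oxygen) and the resulting 4-hydroxy-2-methoxypyrylium ion loses its OH proton on washing, giving the α-methoxy-γ-pyrone rather than the 4-methoxy-2-pyrone, with no stereocentre formed.

**Step 3**
Reactants: 8 11-bromoundecan-1-ol
Product: 9 11-bromoundecyl acetate
Conditions: Ac2O (1.2 equiv), Et3N, DMAP (cat.), CH2Cl2, 0 °C → rt
Reagents that add atoms: acetic anhydride, CC(=O)OC(C)=O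
Why: This is a DMAP-catalysed alcohol acetylation (nucleophilic acyl substitution), which is fast at room temperature and leaves the primary bromide untouched, with no stereocentre formed.

**Step 4**
Reactants: 7 2-methoxy-3,5-dimethyl-4H-pyran-4-one; 9 11-bromoundecyl acetate
Product: 11 11-(6-methoxy-3,5-dimethyl-4-oxo-4H-pyran-2-yl)undecyl acetate (target), via pyronylzinc chloride 10 (not isolated)
Conditions: 7 (1.3 equiv), TMPZnCl·LiCl (1.4 equiv), THF, 25 °C, 2 h; then 9 (1.0 equiv), PdCl2(IPr)(3-chloropyridine) (4 mol %), LiBr (3 equiv), THF/NMP 2:1, 25 → 40 °C
Reagents that add atoms: none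
Why: Proposed new method: C6–H is the only ring C–H and the most acidic site of 7 (sp2, α to the ring oxygen, with no γ-alkyl hydrogens to compete), so the hindered, non-nucleophilic TMPZnCl·LiCl should zincate it as it does C2 of chromones, turning the innately electrophilic C6 (masked acyl carbon and enone β-carbon) into an α-alkoxyvinyl-metal acyl-anion equivalent that has no β-leaving group and so cannot ring-open, and this ester-tolerant donor is then joined to the electrophilic CH2Br carbon of 9 by a Pd–NHC Negishi sp2–sp3 coupling that outruns β-hydride elimination, the closest known reaction types being α-metalation of enol ethers and TMP-zincation/Negishi coupling of chromones, with no stereocentre formed.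

**Compound list**
1 | methyl 2-methyl-3-oxopentanoate (racemic) | CCC(=O)C(C)C(=O)OC | starting material
2 | methyl formate | COC=O | starting material
3 | sodium lithium dienolate (dianion) of methyl 2-methyl-3-oxopentanoate | CC=C([O-])C(C)=C([O-])OC.[Na+].[Li+] | intermediate
4 | methyl 2,4-dimethyl-3,5-dioxopentanoate (mainly the hydroxymethylene enol) | COC(=O)C(C)C(=O)C(C)C=O | intermediate
5 | 4-hydroxy-3,5-dimethyl-2H-pyran-2-one | Cc1coc(=O)c(C)c1O | intermediate
6 | 4-hydroxy-2-methoxy-3,5-dimethylpyrylium trifluoromethanesulfonate | COc1[o+]cc(C)c(O)c1C.[O-]S(=O)(=O)C(F)(F)F | intermediate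
7 | 2-methoxy-3,5-dimethyl-4H-pyran-4-one | COc1occ(C)c(=O)c1C | intermediate
8 | 11-bromoundecan-1-ol | OCCCCCCCCCCCBr | starting material
9 | 11-bromoundecyl acetate | CC(=O)OCCCCCCCCCCCBr | intermediate
10 | chloro(6-methoxy-3,5-dimethyl-4-oxo-4H-pyran-2-yl)zinc, LiCl complex | COc1oc([Zn]Cl)c(C)c(=O)c1C.[Li+].[Cl-] | intermediate
11 | 11-(6-methoxy-3,5-dimethyl-4-oxo-4H-pyran-2-yl)undecyl acetate (achiral) | COc1oc(CCCCCCCCCCCOC(C)=O)c(C)c(=O)c1C | target

**Step count**
Total step count: 4. Longest linear sequence: 3 (steps 1, 2 and 4).

**Three steps most likely to fail**

Step 4 is the most likely to fail. The zincation of 7 is unprecedented, the zinc reagent is electron-poor, and protodezincation may compete. The fallback sets out from 7 and comes back at 11. It replaces the metalated pyrone by a radical C–H alkylation. Purchased 12-hydroxydodecanoic acid F1 is acetylated (Ac2O, pyridine) to 12-acetoxydodecanoic acid F2. Oxidative decarboxylation of F2 (AgNO3 cat., (NH4)2S2O8, TFA, MeCN/H2O, 50 °C) releases the 11-acetoxyundecyl radical. This radical adds Minisci-fashion to the free C6 of protonated 7. Oxidation and loss of the C6 proton restore the pyrone and give 11 directly.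

Step 1 is the next risk. Proton transfer during the formylation and deformylation of 4 by the released methoxide can both lower the yield. The fallback sets out from 1 and comes back at 5. It replaces the dianion chemistry by a neutral aminomethylenation. Compound 1 is heated with tert-butoxybis(dimethylamino)methane in toluene. Only the C4 methylene can give a stable enaminone, because C2 carries a single hydrogen. The product is methyl (E)-5-(dimethylamino)-2,4-dimethyl-3-oxopent-4-enoate F3. Warm aq HCl/THF hydrolyses the vinylogous amide and lactonises it to 5.

Step 2 is the third risk, because some 4-methoxy-2-pyrone may form and 7 is small and water-soluble. The fallback sets out from 4 (the crude product of the first acid quench in step 1) and comes back at 7. It keeps the ester methoxy group instead of removing it and re-installing it. PPh3/CCl4/Et3N in THF activates the hydroxymethylene OH in an Appel-type manner. The only nucleophile that can reach the activated carbon through a six-membered ring is the ester enolate oxygen. Addition–elimination therefore gives 7 directly, bypassing 5 and 6 and the O2/O4 regiochemistry question. This fallback makes no compound outside the list (F0).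

**Further compounds**
F1 | step 4 | 12-hydroxydodecanoic acid (purchased input) | OCCCCCCCCCCCC(=O)O
F2 | step 4 | 12-acetoxydodecanoic acid | CC(=O)OCCCCCCCCCCCC(=O)O
F3 | step 1 | methyl (E)-5-(dimethylamino)-2,4-dimethyl-3-oxopent-4-enoate | COC(=O)C(C)C(=O)/C(C)=C/N(C)C
F0 | step 2 | none | none
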